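The runs were generated by integration for substances that don't exist, and the scatter is random.

In a one-step world at constant c(acid), the logarithm of substrate falls on a straight line once the feed ends. Its slope is a pseudo-first-order constant, and you can read a mean one off the runs.

common to all: substrate 0.050 M (fed, over 15 h)
- dusk: acid 0.15 mM; scavenger 0.010 M; run made earlier
- autumn: acid 0.15 mM; scavenger 0.022 M; run made earlier
- flask: acid 0.150 mM; scavenger 0.0150 M; time 25 h

- dusk (time / h: substrate / %, product / %): 2.50: 13.3, 2.1; 8.00: 33.0, 15.5; 15.0: 42.1, 41.2; 20.0: 23.6, 55.6; 30.0: 11.3, 70.8
- autumn (time / h: substrate / %, product / %): 2.50: 15.1, 1.7; 5.00: 24.8, 6.3; 8.00: 34.2, 14.7; 15.0: 43.7, 41.8; 30.0: 10.5, 74.9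

(scatter of a reading: 0.5 percentage points)

* part of the substrate that has reacted at 25 h
* pH of the solution at 25 h

- acid is the free proton; pH is minus the decimal logarithm of its molar concentration
- a reading or a percentage of product counts all its forms, free or not
- what has gone from substrate into another species counts as reacted, even if it can come back
- percentages count the whole charge, also what has not yet gone in

Take the fall of ln c(substrate) per hour from the end of the feed to the last reading. The dusk readings give 0.0877 h⁻¹. The autumn readings give 0.0951 h⁻¹. Both runs had 0.15 mM acid. Autumn had 2.20 times the scavenger of dusk, yet its slope is just 1.08 times as large. So the two runs end close together, at 11.3 % and 10.5 % substrate, and you watch c(acid), not c(scavenger).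

The flask has the same acid and feed, with scavenger between the two. Your tail constant, the mean of the two slopes, is 0.0914 h⁻¹. From a mean 42.9 % substrate at the end of the feed, it leaves 17.2 % at the asked time, so 82.8 % has reacted.

The forecast says 84.5 % and pH 4.2, which on conversion is higher than your figure. Its ground is “Interpolating the convex log decay”.

The flask gives 84.8 % reacted and pH 3.82.

    substrate + acid → weak acid + acid + product (k = 8.80 M⁻¹ min⁻¹)
    weak acid ⇌ conjugate base + acid, settled at all times (K = 1.60 × 10⁻⁹ M)
    substrate → weak acid + product (k = 2.90 × 10⁻⁴ min⁻¹)
    substrate + weak acid ⇌ idle adduct, settled at all times (K = 61.0 M⁻¹)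
    weak acid + scavenger → scavenged by-product (k = 0.990 M⁻¹ min⁻¹)
    crystals ⇌ product, rate k6*(cs6 - [product]) while solid is left; crystals form when [product] > cs6 (solubility = 39.0 mM, k = 0.00410 min⁻¹)
    substrate ⇌ dormant form (K = 0.490, k = 2.20 × 10⁻⁴ min⁻¹)

At 13.0 h in this flask, the step through acid used substrate 4.6 times as fast as the conversion without acid. From the end of the feed to the asked time, the slope in this flask was 0.104 h⁻¹, steeper than the tail constant of 0.0914 h⁻¹. Conversion shifts by 5 points if acid moves alone to 0.112 mM or 0.217 mM, so a run at those charges would part from the forecast.

Read the same flask at 2.5 d. From 15.2 %, the tail constant leaves 0.621 % substrate. The computed neighbour holds more than that, 2.84 %, with 97.2 % reacted.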